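At early times the nucleophile meets the electrophile at its full charge; this examination asks what the electrophile sees after that.

in all of them: electrophile 2.0 mM; gas 0.071 mM (held); time 25 s

| flask | nucleophile |
|---|---|
| south | 4.00 mM |
| north | 6.00 mM |
| west | 9.00 mM |

    nucleophile + acid set free ⇌ protonated nucleophile, settled at all times (K1 = 7.3 × 10⁵ M⁻¹)
    electrophile + target → side product (k2 = 51 M⁻¹ s⁻¹)
    gas ⇌ free base, rate k3*(csat - [free base]) (k3 = 5.3 s⁻¹, csat = 0.071 mM)
    acid set free + free base ⇌ salt of the base, settled at all times (K4 = 1.9 × 10⁶ M⁻¹)
    electrophile + nucleophile → acid set free + target (k5 = 19 M⁻¹ s⁻¹)
    nucleophile ⇌ dormant form (K6 = 2.7, k6 = 0.086 s⁻¹)

- percentages count the electrophile that a species holds: one side product counts as two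
- at the start none of free base is dissolved
- run time (south): 25 s

- part of the electrophile that has reacted at the end, south
- part of the electrophile that has reacted at the end, north
- part of the electrophile that has reacted at the end, west
- what raising the concentration of nucleophile from its lowest to its highest value here does to the part of the electrophile that has reacted (changes below 5 percentage points count as none) (it rises / it falls / no change)

Where must each flask end? Neither step that consumes electrophile has a way back, so the end state is electrophile fully converted, and the asked conversion is a question of how fast that state is approached.

Who takes the nucleophile first? In south, just after the start, the forward step to the dormant form uses nucleophile 2.3 times as fast as the electrophile does. That balance relaxes with a half-life of 5.88 s, shorter than the 9.1 s the electrophile would need with nucleophile as charged. So I treat the balance as set: of nucleophile and dormant form together, the free share is one over one plus K6, or 27.0 %. This gives a working nucleophile of 1.08 mM in south, a pseudo-first-order partner for the electrophile.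

Is that the whole drain? No. Target also consumes electrophile, with 51 M⁻¹ s⁻¹ against 19 M⁻¹ s⁻¹. I expect target to climb until it is used as fast as it is made. The electrophile cancels from that balance, leaving a quasi-steady plateau of k5[nucleophile]/k2, 0.403 mM in south. In south the half-life of target by the side step alone, electrophile as charged, is 6.8 s, shorter than the run. On the plateau each electrophile lost to nucleophile takes a second one with it. The electrophile then decays with τ = 24.3 s in south, the electrophile time constant, one over twice k5 times the working nucleophile. For north τ is 16.2 s, and for west 10.8 s.

What do you commit to? One minus exp(−t/τ) gives 64.2 % for south, 78.6 % for north and 90.1 % for west. The trend is it rises, since τ shrinks with the charge.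

Your working nucleophile stands still. Does it? No. The step to target consumes it, and acid set free protonates it: in south, K1[nucleophile] starts at 2900 against 135 for K4 times saturated free base, so I expect the free base to take the smaller part of that acid. These two lower the working amount as the run goes, while the head start at full charge pushes the other way, and I size none of them.

The forecast reads 70 %, 84 % and 92 % for south, north and west, above mine in each flask, with the trend it rises: “the reacted share climbs clearly from the lowest to the highest nucleophile level”.

The simulation gives 67.6 %, 82.0 % and 92.6 % for south, north and west; the trend is it rises, by 25 percentage points.

South ends with 32 % of its electrophile where τ leaves 35.8 %. The neighbouring flask is south with nucleophile cut to 2.4 mM. There τ lengthens to 40.6 s, which leaves 54.0 % of the electrophile, on a target plateau of 12.1 %. That neighbouring flask ends with 51.3 % as electrophile, 10.4 % as target and 38.3 % as side product, so 48.7 % has reacted.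

(The constants are made up; the flask was simulated.)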